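**Plan**

1. Both halves are numbered as 2-arylchroman-4-ones: unit 1 is the flavanone half (benzo ring A, pyranone ring C), unit 2 the 3-hydroxyflavanone half (benzo ring D, pyranone ring F). Rings A and D are the same 5,7-dihydroxybenzo ring and touch rings C and F only along C4a–C8a, which in a 2-aryl-2,3-dihydropyran-4-one is simply the enone C=C; both benzo rings can therefore be grown last.
2. Retrosynthesis: after removal of the acetyl and benzyl groups, C4a–C5 and C8–C8a are cut in ring A and in ring D (four C–C bonds). This leaves the bis(5-sulfinyl-dihydropyranone) 11 and two molecules of 1-methoxy-1,3-bis(trimethylsilyloxy)butadiene 14. The two C–S bonds, the biaryl bond and the C3–O bond of unit 2 are cut next, back to one bromoaryl dihydropyranone 5, which comes from aldehyde 2 and Danishefsky's diene.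
3. Forward: the pyranone ring (future rings C and F) is made first by hetero-Diels–Alder reaction. One portion is acetoxylated at C3 and one is borylated, the two are joined by Suzuki coupling, and both enones are sulfenylated and oxidised. Rings A and D are then closed together, followed by deacetylation and hydrogenolysis.
4. Stereochemistry: C2 of both units comes from the single (S)-BINOL–Ti(OiPr)4-catalysed hetero-Diels–Alder step (both halves need the same face). C3 of unit 2 comes from substrate-controlled trans acetoxylation. Sulfur and the cycloadduct centres are not kept.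

Key step: step 10

Assumption: the (S)-BINOL–Ti(OiPr)4 catalyst is taken to send the diene to the Si face of the aryl aldehyde (2S product); if the configuration found for 5 is the opposite, (R)-BINOL is used with no other change.

**Route**

Step 1
Reactants: 1 3-bromo-4-hydroxybenzaldehyde
Product: 2 4-(benzyloxy)-3-bromobenzaldehyde
Conditions: BnBr, K2CO3, DMF, rt
Reagents that add atoms: benzyl bromide, BrCc1ccccc1
Why: Williamson ether synthesis on the phenoxide, which protects the future 4'-hydroxyl as a benzyl ether that lasts until the final hydrogenolysis.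

Step 2
Reactants: 2 4-(benzyloxy)-3-bromobenzaldehyde; 3 (E)-1-methoxy-3-(trimethylsilyloxy)buta-1,3-diene
Product: 5 (2S)-2-[4-(benzyloxy)-3-bromophenyl]-2,3-dihydro-4H-pyran-4-one, via silylated Mukaiyama aldol adduct 4 (not isolated)
Conditions: (S)-BINOL (20 mol%), Ti(OiPr)4 (10 mol%), 4 Å MS, Et2O, −20 °C; then TFA, CH2Cl2, 0 °C
Reagents that add atoms: none
Why: Catalytic asymmetric hetero-Diels–Alder reaction of the Mukaiyama aldol/cyclisation type, in which the BINOL–titanium complex delivers the diene terminus to the Si face of the aldehyde to set C2 as S, and TFA then closes adduct 4 to the pyranone with loss of methanol.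

Step 3
Reactants: 5 (2S)-2-[4-(benzyloxy)-3-bromophenyl]-2,3-dihydro-4H-pyran-4-one (one portion)
Product: 6 (2R,3R)-2-[4-(benzyloxy)-3-bromophenyl]-4-oxo-3,4-dihydro-2H-pyran-3-yl acetate
Conditions: Mn(OAc)3·2H2O (4 equiv), benzene, reflux (Dean–Stark)
Reagents that add atoms: manganese triacetate, CC(=O)[O-].CC(=O)[O-].CC(=O)[O-].[Mn+3]
Why: Mn(OAc)3 α'-acetoxylation of an enone, a reaction known for 2-substituted 2,3-dihydropyran-4-ones, in which acetate enters at C3 on the face away from the C2 aryl group, so the new centre is R and trans (diequatorial) to the aryl group.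

Step 4
Reactants: 5 (2S)-2-[4-(benzyloxy)-3-bromophenyl]-2,3-dihydro-4H-pyran-4-one (second portion)
Product: 7 (2S)-2-[4-(benzyloxy)-3-(4,4,5,5-tetramethyl-1,3,2-dioxaborolan-2-yl)phenyl]-2,3-dihydro-4H-pyran-4-one
Conditions: B2pin2, Pd(dppf)Cl2 (3 mol%), KOAc, dioxane, 85 °C
Reagents that add atoms: bis(pinacolato)diboron, CC1(C)OB(OC1(C)C)B1OC(C)(C)C(C)(C)O1
Why: Miyaura borylation of the aryl bromide, in which the weak base KOAc leaves the enone and the C2 centre untouched.

Step 5
Reactants: 6 (2R,3R)-2-[4-(benzyloxy)-3-bromophenyl]-4-oxo-3,4-dihydro-2H-pyran-3-yl acetate; 7 (2S)-2-[4-(benzyloxy)-3-(4,4,5,5-tetramethyl-1,3,2-dioxaborolan-2-yl)phenyl]-2,3-dihydro-4H-pyran-4-one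
Product: 8 (2R,3R)-2-{4-(benzyloxy)-3-[2-(benzyloxy)-5-((2S)-4-oxo-3,4-dihydro-2H-pyran-2-yl)phenyl]phenyl}-4-oxo-3,4-dihydro-2H-pyran-3-yl acetate
Conditions: Pd(OAc)2 (5 mol%), SPhos (10 mol%), CsF (3 equiv), dioxane, 80 °C
Reagents that add atoms: none
Why: Suzuki–Miyaura coupling with a biarylphosphine ligand suited to the doubly ortho-alkoxylated biaryl, run with anhydrous fluoride as base so that the acetate and the enolisable C3–H of unit 2 are spared.

Step 6
Reactants: 8 the bis-pyranone of step 5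
Product: 10 bis(5-p-tolylsulfanyl) derivative of 8, via bis(chlorosulfide) adduct 9 (not isolated)
Conditions: 4-MeC6H4SH, NCS, CH2Cl2, 0 °C (gives 4-MeC6H4SCl, 2.4 equiv); then 8, −78 to 0 °C; then Et3N, 0 °C to rt
Reagents that add atoms: 4-methylbenzenesulfenyl chloride, made in the flask from 4-methylbenzenethiol and N-chlorosuccinimide, Cc1ccc(SCl)cc1
Why: Electrophilic sulfenylation of an enol ether by addition–elimination, in which the sulfenyl chloride attacks the nucleophilic α-carbon C5 of each vinylogous ester, chloride caps the oxocarbenium ion at C6 (adduct 9) and Et3N removes HCl to restore each enone.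

Step 7
Reactants: 10 bis(5-p-tolylsulfanyl) derivative of 8
Product: 11 bis(5-p-tolylsulfinyl) derivative of 8 (sulfur epimers)
Conditions: mCPBA (2.0 equiv), CH2Cl2, −78 °C
Reagents that add atoms: mCPBA, OOC(=O)c1cccc(Cl)c1
Why: Sulfide-to-sulfoxide oxidation with one equivalent of peracid per sulfur at low temperature, which should stop before the sulfone; the sulfur epimers are carried on together because sulfur is lost in step 10.

Step 8
Reactants: 12 methyl acetoacetate
Product: 13 methyl 3-(trimethylsilyloxy)but-2-enoate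
Conditions: TMSCl, Et3N, hexane, rt
Reagents that add atoms: chlorotrimethylsilane, C[Si](C)(C)Cl
Why: O-silylation of the enol form of a β-keto ester (silyl enol ether formation) under amine base.

Step 9
Reactants: 13 methyl 3-(trimethylsilyloxy)but-2-enoate
Product: 14 1-methoxy-1,3-bis(trimethylsilyloxy)buta-1,3-diene
Conditions: LDA, THF, −78 °C; then TMSCl, −78 °C to rt
Reagents that add atoms: chlorotrimethylsilane, C[Si](C)(C)Cl
Why: Kinetic γ-deprotonation of the silyl enol ether by LDA and O-silylation of the dienolate, the standard preparation of this bis(silyloxy)diene.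

Step 10
Reactants: 11 bis(5-p-tolylsulfinyl) derivative of 8; 14 1-methoxy-1,3-bis(trimethylsilyloxy)buta-1,3-diene (two equivalents react; about six are used)
Product: 17 (2S)-2-{4-(benzyloxy)-3-[2-(benzyloxy)-5-((2R,3R)-3-acetoxy-5,7-dihydroxy-4-oxochroman-2-yl)phenyl]phenyl}-5,7-dihydroxychroman-4-one, via bis-cycloadduct 15 (not isolated), via bis(cyclohexadiene ketal) 16 (not isolated)
Conditions: 14 (6 equiv), PhMe, 60 °C (sealed), then 80 °C; then 1 M aq HCl, THF, 0 °C to rt
Reagents that add atoms: none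
Why: Proposed new method: each sulfinyl-bearing enone C4a=C8a (C5=C6 of a pyranone) should serve as the 2π partner of the electron-rich diene in a normal-demand (4+2) cycloaddition, the CH2 terminus of 14 bonding to the oxygen-bearing β-carbon C8a and the ketene acetal carbon to C4a, so that ring A and ring D each close by one intermolecular suprafacial (4+2) event that forms C8–C8a and C4a–C5 (15). Because the addition is cis, the sulfinyl group on C4a lies syn to H8a, and thermal syn-elimination of 4-methylbenzenesulfenic acid restores C4a=C8a with the O1–C8a bond intact (16); aqueous acid then strips the silyl groups, the C5 hemiketal loses methanol and the diketo form tautomerises to the 5,7-dihydroxybenzene ring. The closest known reactions are Diels–Alder additions of oxygenated dienes to 2-sulfinyl enones and sulfinylquinones followed by sulfenic acid loss, and benzannulations of 3-acceptor-substituted chromones with 1,3-bis(silyloxy)dienes. No new stereocentre is kept, since the centres formed at C4a, C8a and C5 vanish on aromatisation, while C2 of unit 1 and C2/C3 of unit 2 are untouched because the neutral thermal conditions generate no enolate that could expel O1 or epimerise C3. The step needs regioselectivity (C8 to C8a rather than to C4a), which the matched polarisation of the diene and the doubly activated enone should secure, and cycloaddition in preference to stepwise Michael addition followed by ring opening or aldol closure onto C4, which the absence of any Lewis acid is meant to secure; the excess diene also silylates the sulfenic acid set free.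

Step 11
Reactants: 17 the 3-O-acetyl compound of step 10
Product: 18 (2S)-2-{4-(benzyloxy)-3-[2-(benzyloxy)-5-((2R,3R)-3,5,7-trihydroxy-4-oxochroman-2-yl)phenyl]phenyl}-5,7-dihydroxychroman-4-one
Conditions: HCl (1.25 M in MeOH), CH2Cl2, rt
Reagents that add atoms: none
Why: Acid-catalysed transesterification (methanolysis) removes the secondary acetate without base, so the 5-hydroxychromanones cannot open to chalcones and C2 and C3 should keep their configuration.

Step 12
Reactants: 18 the di-O-benzyl compound of step 11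
Product: 19 CNP0201582.1
Conditions: H2 (1 atm), Pd/C (10%), EtOAc–MeOH, rt
Reagents that add atoms: none
Why: Hydrogenolysis of aryl benzyl ethers over palladium on carbon, standard for benzylated flavanones and dihydroflavonols, under which the hydrogen-bonded C4 ketones and the C2–O1 bonds should not be reduced.

**Compound list**

1 | 3-bromo-4-hydroxybenzaldehyde | O=Cc1ccc(O)c(Br)c1 | starting material
2 | 4-(benzyloxy)-3-bromobenzaldehyde | O=Cc1ccc(OCc2ccccc2)c(Br)c1 | intermediate
3 | (E)-1-methoxy-3-(trimethylsilyloxy)buta-1,3-diene (Danishefsky's diene) | CO/C=C/C(=C)O[Si](C)(C)C | starting material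
4 | (1E,5S)-5-[4-(benzyloxy)-3-bromophenyl]-1-methoxy-5-(trimethylsilyloxy)pent-1-en-3-one | CO/C=C/C(=O)C[C@H](O[Si](C)(C)C)c1ccc(OCc2ccccc2)c(Br)c1 | intermediate (not isolated)
5 | (2S)-2-[4-(benzyloxy)-3-bromophenyl]-2,3-dihydro-4H-pyran-4-one | O=C1C[C@@H](c2ccc(OCc3ccccc3)c(Br)c2)OC=C1 | intermediate
6 | (2R,3R)-2-[4-(benzyloxy)-3-bromophenyl]-4-oxo-3,4-dihydro-2H-pyran-3-yl acetate (2,3-trans) | CC(=O)O[C@@H]1[C@@H](c2ccc(OCc3ccccc3)c(Br)c2)OC=CC1=O | intermediate
7 | (2S)-2-[4-(benzyloxy)-3-(4,4,5,5-tetramethyl-1,3,2-dioxaborolan-2-yl)phenyl]-2,3-dihydro-4H-pyran-4-one | O=C1C[C@@H](c2ccc(OCc3ccccc3)c(B3OC(C)(C)C(C)(C)O3)c2)OC=C1 | intermediate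
8 | (2R,3R)-2-{4-(benzyloxy)-3-[2-(benzyloxy)-5-((2S)-4-oxo-3,4-dihydro-2H-pyran-2-yl)phenyl]phenyl}-4-oxo-3,4-dihydro-2H-pyran-3-yl acetate (2,2'-bis(benzyloxy)biphenyl with the unit 1 pyranone at C5 and the acetoxylated unit 2 pyranone at C5') | O=C1C[C@@H](c2ccc(OCc3ccccc3)c(-c3cc([C@H]4OC=CC(=O)[C@@H]4OC(C)=O)ccc3OCc3ccccc3)c2)OC=C1 | intermediate
9 | 8 with Cl on C6 and 4-methylphenylsulfanyl on C5 of each pyranone, C5–C6 saturated (new centres not assigned) | O=C1C[C@@H](c2ccc(OCc3ccccc3)c(-c3cc([C@H]4OC(Cl)C(Sc5ccc(C)cc5)C(=O)[C@@H]4OC(C)=O)ccc3OCc3ccccc3)c2)OC(Cl)C1Sc1ccc(C)cc1 | intermediate (not isolated)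
10 | 8 with a 4-methylphenylsulfanyl group on C5 of each pyranone | O=C1C[C@@H](c2ccc(OCc3ccccc3)c(-c3cc([C@H]4OC=C(Sc5ccc(C)cc5)C(=O)[C@@H]4OC(C)=O)ccc3OCc3ccccc3)c2)OC=C1Sc1ccc(C)cc1 | intermediate
11 | 8 with a 4-methylphenylsulfinyl group on C5 of each pyranone (sulfur epimers, carbon centres as in 8) | O=C1C[C@@H](c2ccc(OCc3ccccc3)c(-c3cc([C@H]4OC=C(S(=O)c5ccc(C)cc5)C(=O)[C@@H]4OC(C)=O)ccc3OCc3ccccc3)c2)OC=C1S(=O)c1ccc(C)cc1 | intermediate
12 | methyl acetoacetate | CC(=O)CC(=O)OC | starting material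
13 | methyl 3-(trimethylsilyloxy)but-2-enoate (geometric isomers, one shown) | COC(=O)/C=C(/C)O[Si](C)(C)C | intermediate
14 | 1-methoxy-1,3-bis(trimethylsilyloxy)buta-1,3-diene (either geometry, one shown) | C=C(O[Si](C)(C)C)/C=C(/OC)O[Si](C)(C)C | intermediate
15 | bis-cycloadduct: each pyranone cis-fused across C4a–C8a to a cyclohexene ring with C5(OMe)(OSiMe3), C6=C7(OSiMe3) and C8H2, sulfinyl on C4a (new centres not assigned) | O=C1C[C@@H](c2ccc(OCc3ccccc3)c(-c3cc([C@H]4OC5CC(O[Si](C)(C)C)=CC(OC)(O[Si](C)(C)C)C5(S(=O)c5ccc(C)cc5)C(=O)[C@@H]4OC(C)=O)ccc3OCc3ccccc3)c2)OC2CC(O[Si](C)(C)C)=CC(OC)(O[Si](C)(C)C)C12S(=O)c1ccc(C)cc1 | intermediate (not isolated)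
16 | bis(cyclohexadiene ketal): each unit a 5-methoxy-5,7-bis(trimethylsilyloxy)-5,8-dihydrochroman-4-one with C4a=C8a and C6=C7 (C5 not assigned) | O=C1C[C@@H](c2ccc(OCc3ccccc3)c(-c3cc([C@H]4OC5=C(C(=O)[C@@H]4OC(C)=O)C(OC)(O[Si](C)(C)C)C=C(O[Si](C)(C)C)C5)ccc3OCc3ccccc3)c2)OC2=C1C(OC)(O[Si](C)(C)C)C=C(O[Si](C)(C)C)C2 | intermediate (not isolated)
17 | (2S)-2-{4-(benzyloxy)-3-[2-(benzyloxy)-5-((2R,3R)-3-acetoxy-5,7-dihydroxy-4-oxochroman-2-yl)phenyl]phenyl}-5,7-dihydroxychroman-4-one | O=C1C[C@@H](c2ccc(OCc3ccccc3)c(-c3cc([C@H]4Oc5cc(O)cc(O)c5C(=O)[C@@H]4OC(C)=O)ccc3OCc3ccccc3)c2)Oc2cc(O)cc(O)c21 | intermediate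
18 | (2S)-2-{4-(benzyloxy)-3-[2-(benzyloxy)-5-((2R,3R)-3,5,7-trihydroxy-4-oxochroman-2-yl)phenyl]phenyl}-5,7-dihydroxychroman-4-one | O=C1C[C@@H](c2ccc(OCc3ccccc3)c(-c3cc([C@H]4Oc5cc(O)cc(O)c5C(=O)[C@@H]4O)ccc3OCc3ccccc3)c2)Oc2cc(O)cc(O)c21 | intermediate
19 | CNP0201582.1, (2S)-5,7-dihydroxy-2-{4-hydroxy-3-[2-hydroxy-5-((2R,3R)-3,5,7-trihydroxy-4-oxochroman-2-yl)phenyl]phenyl}chroman-4-one | O=C1C[C@@H](c2ccc(O)c(-c3cc([C@H]4Oc5cc(O)cc(O)c5C(=O)[C@@H]4O)ccc3O)c2)Oc2cc(O)cc(O)c21 | target

**Step count**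

Total: 12 steps. Longest linear sequence: 9 steps (1, 2, 3, 5, 6, 7, 10, 11, 12); steps 4, 8 and 9 are side branches.

**Steps most likely to fail**

Step 10. The alkoxy group on C8a may damp the dienophile so that no cycloaddition takes place below the temperature at which the diene decays. Alternatively, traces of acid or silyl transfer to the sulfoxide oxygen may turn the reaction into a stepwise Michael addition, after which the enolate expels O1 or the acetoacetate carbon closes onto C4 instead of C4a closing onto the ester carbon.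

The fallback uses known chemistry only, sets out from 2 and comes back at 19; rings A and D are brought in as ready-made phloroglucinol rings:
- Knoevenagel condensation of 2 with tert-butyl 3-[2,4-bis(benzyloxy)-6-hydroxyphenyl]-3-oxopropanoate (piperidine, AcOH) would give tert-butyl 2-[2,4-bis(benzyloxy)-6-hydroxybenzoyl]-3-[4-(benzyloxy)-3-bromophenyl]prop-2-enoate F1.
- A quinine- or quinidine-derived thiourea (the pseudoenantiomer that gives the 2S ring) would close the chromanone by asymmetric oxa-Michael addition to tert-butyl (2S)-5,7-bis(benzyloxy)-2-[4-(benzyloxy)-3-bromophenyl]-4-oxochromane-3-carboxylate F2.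
- TsOH in warm toluene would remove the ester group to give (2S)-5,7-bis(benzyloxy)-2-[4-(benzyloxy)-3-bromophenyl]chroman-4-one F3.
- One portion of F3 would be silylated (TMSOTf, Et3N) to (2S)-5,7-bis(benzyloxy)-2-[4-(benzyloxy)-3-bromophenyl]-4-(trimethylsilyloxy)-2H-chromene F4. Rubottom oxidation with dimethyldioxirane, anti to the aryl group, would then give (2R,3R)-5,7-bis(benzyloxy)-2-[4-(benzyloxy)-3-bromophenyl]-3-hydroxychroman-4-one F5.
- A second portion of F3 would be borylated as in step 4 to the pinacol boronate (2S)-5,7-bis(benzyloxy)-2-[4-(benzyloxy)-3-(4,4,5,5-tetramethyl-1,3,2-dioxaborolan-2-yl)phenyl]chroman-4-one F6.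
- Suzuki coupling of F5 with F6 under the conditions of step 5 would give the hexa-O-benzyl ether of the target F7, and hydrogenolysis as in step 12 would give 19.

Step 6. Electrophilic attack at C5 of the carbonyl-deactivated enol ethers may be slow, so that chlorination or sulfenylation of the electron-rich biaryl competes, or the chloro adduct may hydrolyse at C6 before HCl is eliminated.

The fallback sets out from 8 and comes back at 10. Both enone α-carbons would be iodinated with I2 and pyridine in CH2Cl2 (Johnson α-iodination) to the bis(5-iodo) derivative of 8 F8. Palladium-catalysed C–S coupling with 4-methylbenzenethiol (Pd2(dba)3, Xantphos, iPr2NEt, dioxane, 80 °C) would then give 10.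

Step 5. Fluoride may cleave the acetate or enolise C3 of unit 2, which would lead to epimerisation or to opening of the pyranone ring by loss of O1.

The fallback sets out from 5 and comes back at 8. Stannylation of 5 with hexamethylditin and Pd(PPh3)4 in toluene would give (2S)-2-[4-(benzyloxy)-3-(trimethylstannyl)phenyl]-2,3-dihydro-4H-pyran-4-one F9. Base-free Stille coupling of F9 with 6 (Pd(PPh3)4, CuI, DMF, 60 °C) would then give 8.

Further compounds
F1 | step 10 | tert-butyl 2-[2,4-bis(benzyloxy)-6-hydroxybenzoyl]-3-[4-(benzyloxy)-3-bromophenyl]prop-2-enoate | CC(C)(C)OC(=O)C(=Cc1ccc(OCc2ccccc2)c(Br)c1)C(=O)c1c(O)cc(OCc2ccccc2)cc1OCc1ccccc1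
F2 | step 10 | tert-butyl (2S)-5,7-bis(benzyloxy)-2-[4-(benzyloxy)-3-bromophenyl]-4-oxochromane-3-carboxylate | CC(C)(C)OC(=O)C1C(=O)c2c(OCc3ccccc3)cc(OCc3ccccc3)cc2O[C@@H]1c1ccc(OCc2ccccc2)c(Br)c1
F3 | step 10 | (2S)-5,7-bis(benzyloxy)-2-[4-(benzyloxy)-3-bromophenyl]chroman-4-one | O=C1C[C@@H](c2ccc(OCc3ccccc3)c(Br)c2)Oc2cc(OCc3ccccc3)cc(OCc3ccccc3)c21
F4 | step 10 | (2S)-5,7-bis(benzyloxy)-2-[4-(benzyloxy)-3-bromophenyl]-4-(trimethylsilyloxy)-2H-chromene | C[Si](C)(C)OC1=C[C@@H](c2ccc(OCc3ccccc3)c(Br)c2)Oc2cc(OCc3ccccc3)cc(OCc3ccccc3)c21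
F5 | step 10 | (2R,3R)-5,7-bis(benzyloxy)-2-[4-(benzyloxy)-3-bromophenyl]-3-hydroxychroman-4-one | Brc1cc([C@H]2Oc3cc(OCc4ccccc4)cc(OCc4ccccc4)c3C(=O)[C@@H]2O)ccc1OCc1ccccc1
F6 | step 10 | (2S)-5,7-bis(benzyloxy)-2-[4-(benzyloxy)-3-(4,4,5,5-tetramethyl-1,3,2-dioxaborolan-2-yl)phenyl]chroman-4-one | O=C1C[C@@H](c2ccc(OCc3ccccc3)c(B3OC(C)(C)C(C)(C)O3)c2)Oc2cc(OCc3ccccc3)cc(OCc3ccccc3)c21
F7 | step 10 | hexa-O-benzyl ether of the target (5,7-di-O-benzyl on rings A and D, 4'-O-benzyl on both aryl rings, free 3-OH) | O=C1C[C@@H](c2ccc(OCc3ccccc3)c(-c3cc([C@H]4Oc5cc(OCc6ccccc6)cc(OCc6ccccc6)c5C(=O)[C@@H]4O)ccc3OCc3ccccc3)c2)Oc2cc(OCc3ccccc3)cc(OCc3ccccc3)c21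
F8 | step 6 | bis(5-iodo) derivative of 8 | O=C1C[C@@H](c2ccc(OCc3ccccc3)c(-c3cc([C@H]4OC=C(I)C(=O)[C@@H]4OC(C)=O)ccc3OCc3ccccc3)c2)OC=C1I
F9 | step 5 | (2S)-2-[4-(benzyloxy)-3-(trimethylstannyl)phenyl]-2,3-dihydro-4H-pyran-4-one | O=C1C[C@@H](c2ccc(OCc3ccccc3)c([Sn](C)(C)C)c2)OC=C1
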